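**Retrosynthetic overview**
- Target 17 comes from triacetate 16 by acid methanolysis of the O3, O4 and O6 acetates, which leaves the O5 and O7 benzoates.
- The strategy rests on the cyclohexene ring carrying four contiguous all-cis oxygens on C3–C6, with O3 and O6 1,4-cis across the C1=C2 alkene and cis to O4 and O5. Both C–O bonds are made at once by palladium-catalysed, anodically driven cis-1,4-diacetoxylation of the C6=C1–C2=C3 diene 14.
- Diene 14 comes from selenoxide elimination after selenide opening of the 3,4-epoxide 7. The epoxide comes from Mitsunobu cyclodehydration of methyl shikimate and is what distinguishes O4 (later acetate) from O5 (benzoate).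
- The only ring, the cyclohexene, is taken intact from (−)-shikimic acid and no ring is formed. C4 and C5 keep the shikimate configuration, and the wrongly configured shikimate carbinol (target C3) becomes a diene carbon.

Key step: step 8

Remark: locants in the text are those of the target (C7 is the CH2O carbon on C1; shikimate C1–C6 correspond to target C1, C6, C5, C4, C3, C2), systematic names carry their own locants, and it is assumed that the bulky palladium fragment binds the diene face anti to the two ester groups.

**Step 1**
Reactants: 1 (−)-shikimic acid; 2 methanol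
Product: 3 methyl shikimate
Conditions: MeOH, camphorsulfonic acid (cat.), reflux
Reagents that add atoms: methanol, CO
Why: Fischer esterification of the conjugated acid in excess methanol, which does not touch the three carbinol stereocentres.

**Step 2**
Reactants: 3 methyl shikimate
Product: 4 methyl (1S,5R,6R)-5-hydroxy-7-oxabicyclo[4.1.0]hept-3-ene-3-carboxylate (3,4-epoxide on the face of the 5-OH)
Conditions: PPh3, DIAD, THF, 0 °C → rt
Reagents that add atoms: none
Why: Mitsunobu cyclodehydration of the trans-3,4-diol, in which the less hindered 3-OH (next to the ring CH2) is activated as the oxyphosphonium and displaced by O4 in an intramolecular SN2 reaction with inversion at C3, placing the epoxide cis to the 5-OH, while the cis-4,5-diol cannot close; this behaviour is established for methyl shikimate itself.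

**Step 3**
Reactants: 4 epoxy ester
Product: 5 (1R,2R,6S)-4-(hydroxymethyl)-7-oxabicyclo[4.1.0]hept-3-en-2-ol
Conditions: i-Bu2AlH (3.5 equiv), CH2Cl2, −78 °C; aq. potassium sodium tartrate
Reagents that add atoms: none
Why: 1,2-reduction of the α,β-unsaturated ester to the allylic alcohol by diisobutylaluminium hydride, which at −78 °C is much faster than hydride opening of the unactivated epoxide, so no stereocentre is affected.

**Step 4**
Reactants: 5 epoxy diol; 6 benzoyl chloride
Product: 7 [(1S,5R,6S)-5-(benzoyloxy)-7-oxabicyclo[4.1.0]hept-3-en-3-yl]methyl benzoate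
Conditions: BzCl (2.3 equiv), Et3N, DMAP (cat.), CH2Cl2, 0 °C
Reagents that add atoms: benzoyl chloride, O=C(Cl)c1ccccc1
Why: DMAP-catalysed acylation of the only two free hydroxyls (O7 primary allylic, O5 secondary allylic) while O4 stays masked in the epoxide, which fixes the benzoate on O5 and not on O4.

**Step 5**
Reactants: 7 dibenzoate epoxide; 8 diphenyl diselenide
Product: 10 [(3R,4R,5R)-3-(benzoyloxy)-4-hydroxy-5-(phenylselanyl)cyclohex-1-en-1-yl]methyl benzoate, via sodium benzeneselenolate 9 (not isolated)
Conditions: (PhSe)2, NaBH4, EtOH, 0 °C; then AcOH, 7 in THF, 0 °C → rt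
Reagents that add atoms: diphenyl diselenide, c1ccc(cc1)[Se][Se]c1ccccc1
Why: SN2 epoxide opening by the soft selenolate at C3, the carbon remote from the electron-withdrawing 5-benzoate and the one that allows trans-diaxial opening (Fürst–Plattner rule), with inversion at C3 so that selenium lies trans to the freed 4-OH, while the acetic acid buffer keeps the cis 5-benzoate from migrating to O4.

**Step 6**
Reactants: 10 hydroxy selenide; 11 acetic anhydride
Product: 12 [(3R,4R,5R)-4-(acetyloxy)-3-(benzoyloxy)-5-(phenylselanyl)cyclohex-1-en-1-yl]methyl benzoate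
Conditions: Ac2O, pyridine, DMAP (cat.), CH2Cl2, 0 °C → rt
Reagents that add atoms: acetic anhydride, CC(=O)OC(C)=O
Why: DMAP-catalysed acetylation of the single free secondary hydroxyl (O4) with retention, installing the acetate that is removed at the end together with the two acetates of the key step.

**Step 7**
Reactants: 12 acetoxy selenide
Product: 14 [(3R,4S)-4-(acetyloxy)-3-(benzoyloxy)cyclohexa-1,5-dien-1-yl]methyl benzoate, via selenoxide 13 (not isolated)
Conditions: mCPBA (1.05 equiv), CH2Cl2, −78 °C; then i-Pr2NH, −78 °C → rt
Reagents that add atoms: none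
Why: selenide oxidation followed by selenoxide syn-elimination through a five-membered cyclic transition state toward the allylic C2–H and away from the acetoxy-bearing C4, which gives the C2=C3 alkene conjugated with C6=C1, removes the C3 stereocentre and leaves C4 and C5 untouched.

**Step 8**
Reactants: 14 diene; 15 acetic acid
Product: 16 [(3S,4S,5R,6R)-3,4,6-tris(acetyloxy)-5-(benzoyloxy)cyclohex-1-en-1-yl]methyl benzoate
Conditions: Pd(OAc)2 (5 mol %), p-benzoquinone (10 mol %), LiCl (20 mol %), LiOAc (3 equiv), LiClO4 (0.1 M), AcOH, divided cell, Pt anode, constant anode potential, 25 °C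
Reagents that add atoms: acetic acid, CC(=O)O; lithium acetate, [Li+].CC(=O)[O-]
Why: Divalent palladium binds the C6=C1–C2=C3 diene on the face opposite the 4-acetoxy and 5-benzoyloxy groups, external acetate attacks one diene terminus anti to the metal to give an (η3-allyl)palladium chloride, and a second external acetate attacks the other terminus of the quinone-activated allyl, again anti, so that the C3–O and C6–O bonds form cis to each other and the alkene remains at C1=C2; the zerovalent palladium released is returned to the divalent state by benzoquinone, and the hydroquinone is reoxidised at the anode while protons are reduced at the cathode. The closest known reaction is the quinone-mediated palladium-catalysed cis-1,4-diacetoxylation of cyclohexa-1,3-dienes, which has also been run with anodic regeneration of the quinone. No ring is closed. The new stereocentres C3 and C6 are set by substrate control from C4 and C5, because the two ester groups keep the metal off their face and each anti attack then delivers acetate to that same face, giving the all-cis array. The step needs this facial selectivity, 1,4- over 1,2-addition and cis over trans addition; the six-membered ring favours 1,4-addition as in the parent diene, and the chloride ligand blocks the coordination site from which acetate would otherwise migrate syn, while its catalytic amount avoids chloroacetoxylation. Fast reoxidation of zerovalent palladium and the acetate buffer should protect the allylic esters from ionisation and the diene from aromatisation.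

**Step 9**
Reactants: 16 triacetate; 2 methanol
Product: 17 [(3S,4S,5R,6R)-5-(benzoyloxy)-3,4,6-trihydroxycyclohex-1-en-1-yl]methyl benzoate
Conditions: HCl (cat.), MeOH/CH2Cl2, 0 °C → rt, stopped at complete deacetylation
Reagents that add atoms: none
Why: acid-catalysed transesterification (methanolysis) cleaves the three acetates much faster than the conjugated, bulkier benzoates and does not promote base-type acyl migration, so the O5 and O7 benzoates and all four stereocentres should be retained.

**Compound list**
1 | (−)-shikimic acid, (3R,4S,5R)-3,4,5-trihydroxycyclohex-1-ene-1-carboxylic acid | OC(=O)C1=C[C@@H](O)[C@@H](O)[C@H](O)C1 | starting material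
2 | methanol | CO | starting material
3 | methyl shikimate, methyl (3R,4S,5R)-3,4,5-trihydroxycyclohex-1-ene-1-carboxylate | COC(=O)C1=C[C@@H](O)[C@@H](O)[C@H](O)C1 | intermediate
4 | methyl (1S,5R,6R)-5-hydroxy-7-oxabicyclo[4.1.0]hept-3-ene-3-carboxylate (epoxide cis to the hydroxyl) | COC(=O)C1=C[C@@H](O)[C@H]2O[C@H]2C1 | intermediate
5 | (1R,2R,6S)-4-(hydroxymethyl)-7-oxabicyclo[4.1.0]hept-3-en-2-ol | OCC1=C[C@@H](O)[C@H]2O[C@H]2C1 | intermediate
6 | benzoyl chloride | O=C(Cl)c1ccccc1 | starting material
7 | [(1S,5R,6S)-5-(benzoyloxy)-7-oxabicyclo[4.1.0]hept-3-en-3-yl]methyl benzoate | O=C(OCC1=C[C@@H](OC(=O)c2ccccc2)[C@H]2O[C@H]2C1)c1ccccc1 | intermediate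
8 | diphenyl diselenide | c1ccc(cc1)[Se][Se]c1ccccc1 | starting material
9 | sodium benzeneselenolate | [Na+].[Se-]c1ccccc1 | intermediate
10 | [(3R,4R,5R)-3-(benzoyloxy)-4-hydroxy-5-(phenylselanyl)cyclohex-1-en-1-yl]methyl benzoate | O=C(OCC1=C[C@@H](OC(=O)c2ccccc2)[C@@H](O)[C@H]([Se]c2ccccc2)C1)c1ccccc1 | intermediate
11 | acetic anhydride | CC(=O)OC(C)=O | starting material
12 | [(3R,4R,5R)-4-(acetyloxy)-3-(benzoyloxy)-5-(phenylselanyl)cyclohex-1-en-1-yl]methyl benzoate | O=C(OCC1=C[C@@H](OC(=O)c2ccccc2)[C@@H](OC(C)=O)[C@H]([Se]c2ccccc2)C1)c1ccccc1 | intermediate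
13 | [(3R,4R,5R)-4-(acetyloxy)-3-(benzoyloxy)-5-(benzeneseleninyl)cyclohex-1-en-1-yl]methyl benzoate (both configurations at selenium) | O=C(OCC1=C[C@@H](OC(=O)c2ccccc2)[C@@H](OC(C)=O)[C@H]([Se](=O)c2ccccc2)C1)c1ccccc1 | intermediate
14 | [(3R,4S)-4-(acetyloxy)-3-(benzoyloxy)cyclohexa-1,5-dien-1-yl]methyl benzoate | O=C(OCC1=C[C@@H](OC(=O)c2ccccc2)[C@@H](OC(C)=O)C=C1)c1ccccc1 | intermediate
15 | acetic acid | CC(=O)O | starting material
16 | [(3S,4S,5R,6R)-3,4,6-tris(acetyloxy)-5-(benzoyloxy)cyclohex-1-en-1-yl]methyl benzoate | O=C(OCC1=C[C@H](OC(C)=O)[C@H](OC(C)=O)[C@H](OC(=O)c2ccccc2)[C@@H]1OC(C)=O)c1ccccc1 | intermediate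
17 | [(3S,4S,5R,6R)-5-(benzoyloxy)-3,4,6-trihydroxycyclohex-1-en-1-yl]methyl benzoate | O=C(OCC1=C[C@H](O)[C@H](O)[C@H](OC(=O)c2ccccc2)[C@@H]1O)c1ccccc1 | target

**Step count**
Total: 9 steps. Longest linear sequence: 9 steps (fully linear from 1).

**Steps most likely to fail**

Step 8. Facial selectivity may be poor or reversed if an ester carbonyl guides palladium onto the ester-bearing face, which would place the new acetates trans to O4 and O5. The diene may also aromatise in acid, or an allylic ester may ionise on zerovalent palladium before it is reoxidised. The fallback sets out from hydroxy selenide 10 and relies on hydroxyl direction instead of steric control.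
- Oxidation of 10 with mCPBA at −78 °C followed by i-Pr2NH should give, through the hydroxy selenoxide F1 and syn-elimination, the dienol [(3R,4S)-3-(benzoyloxy)-4-hydroxycyclohexa-1,5-dien-1-yl]methyl benzoate F2.
- VO(acac)2 (cat.) with t-BuOOH in CH2Cl2 at 0 °C should epoxidise the C2=C3 alkene on the face of the free 4-OH (hydroxyl-directed epoxidation), giving the syn epoxy alcohol F3.
- Pd(PPh3)4 (cat.) with AcOH in THF at 0 °C should open the vinyl epoxide by anti ionisation at C2 and anti attack of acetate at C6. The net retention puts O6 cis to O3 and gives the 6-O-acetyl derivative of the target F4.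
- Methanolysis of F4 under the conditions of step 9 returns to the route at 17.

Step 9. Acetate and benzoate may not be discriminated fully, and acid may promote migration of the O5 benzoyl group to the newly freed cis neighbours O4 or O6. The fallback sets out from 16 and replaces rate-based solvolysis by enzyme recognition at neutral pH: lipase-catalysed butanolysis (Candida antarctica lipase B, n-BuOH, MTBE, 35 °C) should remove acetates only, since benzoates are poor lipase substrates. It arrives at 17 and makes no new compound.

Step 5. The benzoyl group may migrate from O5 to the O4 alkoxide during opening, and some attack may occur at C4. The fallback sets out from epoxide 7 and avoids both the basic opening and the selenium redox sequence.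
- LiBr with AcOH in THF should open the epoxide under acidic conditions to the trans bromohydrin [(3R,4R,5R)-3-(benzoyloxy)-5-bromo-4-hydroxycyclohex-1-en-1-yl]methyl benzoate F5.
- Ac2O with pyridine should give the bromo acetate F6.
- DBU in toluene should effect anti E2 elimination. Only the C2–H is anti to the C3 bromide (the C4–H is cis to it), so the C2=C3 alkene forms and the route is rejoined at diene 14.

**Further compounds**
F1 | step 8 | [(3R,4R,5R)-3-(benzoyloxy)-4-hydroxy-5-(benzeneseleninyl)cyclohex-1-en-1-yl]methyl benzoate (hydroxy selenoxide, not isolated) | O=C(OCC1=C[C@@H](OC(=O)c2ccccc2)[C@@H](O)[C@H]([Se](=O)c2ccccc2)C1)c1ccccc1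
F2 | step 8 | [(3R,4S)-3-(benzoyloxy)-4-hydroxycyclohexa-1,5-dien-1-yl]methyl benzoate | O=C(OCC1=C[C@@H](OC(=O)c2ccccc2)[C@@H](O)C=C1)c1ccccc1
F3 | step 8 | 2,3-epoxide of F2 on the face of the 4-OH (target locants), 5,7-dibenzoate | O=C(OCC1=C[C@@H](OC(=O)c2ccccc2)[C@@H](O)[C@H]3O[C@@H]13)c1ccccc1
F4 | step 8 | 6-O-acetyl derivative of 17 (all-cis; 3,4-diol, 5,7-dibenzoate) | O=C(OCC1=C[C@H](O)[C@H](O)[C@H](OC(=O)c2ccccc2)[C@@H]1OC(C)=O)c1ccccc1
F0 | step 9 | none | none
F5 | step 5 | [(3R,4R,5R)-3-(benzoyloxy)-5-bromo-4-hydroxycyclohex-1-en-1-yl]methyl benzoate | O=C(OCC1=C[C@@H](OC(=O)c2ccccc2)[C@@H](O)[C@H](Br)C1)c1ccccc1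
F6 | step 5 | [(3R,4R,5R)-4-(acetyloxy)-3-(benzoyloxy)-5-bromocyclohex-1-en-1-yl]methyl benzoate | O=C(OCC1=C[C@@H](OC(=O)c2ccccc2)[C@@H](OC(C)=O)[C@H](Br)C1)c1ccccc1
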